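You cannot keep the solid reagent's 0.130 M free as coupling partner: at balance the dormant form, the partner's resting state, holds 5.8 parts for each free one.

substrate 0.10 M; solid reagent 0.130 M; time 12 h

- why nothing more happens at 12 h, or that something still does (for what has run out or reacted, a solid counts together with what of it has only dissolved) (the coupling partner has run out first / it is still moving / forward and back rates have come level / all of the substrate has reacted)
- part of the substrate gone at 12 h
- the target standing at 12 h, as a percentage of the substrate charged
- the isomer of the product standing at 12 h, as a percentage of the substrate charged

- solid reagent is a solid; its amount is given per volume of the solution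
- at the start none of the solid reagent is in solution
- the reaction counts as stopped when no species that holds the substrate changes by six tenths of a point or more over the second half of the time
- run time (flask): 12 h

    substrate + coupling partner ⇌ target (K1 = 4.4 /M, k1 = 4.3 /M/min)
    target ⇌ isomer of the product (K2 = 0.69, k2 = 0.12 /min)
    solid reagent ⇌ coupling partner, rate k3*(cs3 - [coupling partner]) while solid is left; crystals form when [coupling partner] > cs3 (cs3 = 0.099 M, k3 = 0.051 /min)
    coupling partner ⇌ dormant form (K4 = 5.8, k4 = 0.080 /min)

Does solid stay behind? With c(dormant form) at 5.8 times c(coupling partner), the solution takes up 0.673 M of reagent before crystals stand, more than the charge. So I expect the solid to go, leaving c(coupling partner) near 0.0191 M, below its solubility of 0.099 M.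

Is there time? Dissolving at that level takes about 0.532 h. The partner and dormant form relax with a half-life of 0.123 h, target and isomer of the product with 2.36 min, and the coupling partner has a forward half-life of 1.6 min by step 1 with the substrate as charged. Each is far shorter than 12 h, so I expect a balance, with forward and back rates level.

How far, then? Freeze the split of the reagent and you get 1.09 /M, the pull: the balance ratio of target plus isomer to substrate, per mole per litre of unspent reagent, free plus dormant. On the full charge the ratio is 0.142, so 12.4% of the substrate goes. Taking the spent reagent off gives 11.4%, and once more 11.5%. That splits into 6.79% target and 4.69% isomer.

The forecast says forward and back rates have come level, with conversion 11.5%, target 6.8% and isomer 4.7%, on the grounds that “the dormant form soaks up most of the coupling partner”.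

The simulation gives forward and back rates have come level, with conversion 11.5%, target 6.79% and isomer 4.68%. Substrate still stands at 88.5% after 120 h.

Watch the ratio of products to substrate. In this flask at 12 h, c(coupling partner) is 0.0174 M and c(dormant form) 0.101 M, and the pull on their sum gives 0.129, while the products over the substrate read 0.130. Now take a neighbour flask, the same in its other charges and its time, with 0.052 M of solid reagent. The pull gives a ratio of 0.0569, so 5.38% gone, and after taking off the spent reagent, 4.85%. The neighbour flask gives conversion 4.90%, with c(coupling partner) at 0.00693 M.

Its constants are invented; the rest is arithmetic.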